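**Retrosynthetic overview**
1. Target ⇒ interflavanyl C4–C8 bond, made last: (+)-leucorobinetinidin (C4 electrophile) plus (+)-dihydrorobinetin (C8 nucleophile).
2. Leucorobinetinidin ⇒ dihydrorobinetin by C4=O reduction, so one dihydroflavonol supplies both halves and all four C2/C3 stereocentres.
3. Dihydrorobinetin ⇒ its tetrabenzyl ether ⇒ a 2'-hydroxychalcone by the key disconnection, the O1–C2 and C3–O bonds: enantioselective epoxidation followed by 6-endo phenol ring closure.
4. Chalcone ⇒ 4'-benzyloxy-2'-hydroxyacetophenone plus 3,4,5-tris(benzyloxy)benzaldehyde (Claisen–Schmidt).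
5. Ring order: the pyranone ring is the only ring built (step 2); it serves unchanged as the lower C-ring and, after reduction, as the upper C-ring.

The target was read as robinetinidol-(4α→8)-dihydrorobinetin: upper unit (2R,3S,4S), 2,3-trans-3,4-trans; lower unit (2R,3R), 2,3-trans.

Assumption: 1 and 2 are bought as such (both are catalogue compounds; each is otherwise one benzylation away from 2,4-dihydroxyacetophenone or 3,4,5-trihydroxybenzaldehyde).
Assumption: (S)-BINOL is taken to give the (αR,βS) epoxide, as it does with simple chalcones; if chelation reverses the sense, (R)-BINOL is used.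

**Step 1**
Reactants: 1 4'-(benzyloxy)-2'-hydroxyacetophenone; 2 3,4,5-tris(benzyloxy)benzaldehyde
Product: 3 (E)-1-[4-(benzyloxy)-2-hydroxyphenyl]-3-[3,4,5-tris(benzyloxy)phenyl]prop-2-en-1-one
Conditions: KOH (50% aq), EtOH–THF, rt, 36 h; then 1 M HCl
Reagents that add atoms: none
Why: Claisen–Schmidt aldol condensation, in which the acetophenone enolate adds to the non-enolisable aldehyde and E1cB loss of water gives the conjugated (E)-enone, while the phenoxide and the benzyl ethers are inert to base; no stereocentre is formed.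

**Step 2**
Reactants: 3 (E)-1-[4-(benzyloxy)-2-hydroxyphenyl]-3-[3,4,5-tris(benzyloxy)phenyl]prop-2-en-1-one
Product: 5 (2R,3R)-7-(benzyloxy)-3-hydroxy-2-[3,4,5-tris(benzyloxy)phenyl]chroman-4-one, via (αR,βS)-chalcone epoxide 4 (not isolated)
Conditions: La(OiPr)3 (10 mol %), (S)-BINOL (10 mol %), Ph3P=O (30 mol %), TBHP (1.3 equiv, decane), 4 Å MS, THF, 0 °C → rt, Ar; pH 7 buffer
Reagents that add atoms: tert-butyl hydroperoxide, CC(C)(C)OO
Why: Proposed new method: the free 2'-phenol and the carbonyl of 3 bind La as a κ2-O,O chelate (the binding mode that makes 2'-hydroxychalcones good substrates for chiral Lewis acids), which removes the phenoxide deactivation that normally blocks Weitz–Scheffer epoxidation of such chalcones and holds the s-cis enone in the BINOLate pocket, so that La–OOtBu adds to one face of Cβ and the La enolate closes to the (αR,βS)-epoxide 4, after which the La-bound phenolate opens the benzylic Cβ–O bond 6-endo with inversion to form O1–C2 and give the 2,3-trans (2R,3R) ring (C3 from the epoxidation, C2 by inversion); the closest known reactions are the La–BINOL–Ph3PO/ROOH epoxidation of chalcones that carry no free ortho-phenol and the racemic Algar–Flynn–Oyamada reaction.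

**Step 3**
Reactants: 5 (2R,3R)-7-(benzyloxy)-3-hydroxy-2-[3,4,5-tris(benzyloxy)phenyl]chroman-4-one
Product: 6 (2R,3R)-3,7-dihydroxy-2-(3,4,5-trihydroxyphenyl)chroman-4-one, (+)-dihydrorobinetin
Conditions: H2 (1 atm), 10% Pd/C, EtOAc–MeOH, rt, monitored
Reagents that add atoms: none
Why: Hydrogenolysis of the four aryl benzyl ethers is much faster under neutral 1 atm conditions than reduction of the aryl ketone or cleavage of the C2–O1 bond, and C2/C3 are not epimerised without base.

**Step 4**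
Reactants: 6 (+)-dihydrorobinetin (about one fifth of the material)
Product: 7 (2R,3S,4R)-2-(3,4,5-trihydroxyphenyl)chromane-3,4,7-triol, (+)-leucorobinetinidin
Conditions: NaBH4 (3 equiv), degassed EtOH, 0 °C → rt, N2; AcOH to pH 6 at 0 °C; used crude
Reagents that add atoms: none
Why: Borohydride reduction of the C4 ketone, with axial hydride delivery to the half-chair giving mainly the 3,4-trans (4R) alcohol; the C4 configuration does not matter because C4 is ionised in step 5, and C2/C3 are untouched (C3 becomes S only through CIP priority change).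

**Step 5**
Reactants: 7 (+)-leucorobinetinidin; 6 (+)-dihydrorobinetin (4 equiv, excess recovered)
Product: 9 (2R,3R)-3,7-dihydroxy-8-[(2R,3S,4S)-3,7-dihydroxy-2-(3,4,5-trihydroxyphenyl)chroman-4-yl]-2-(3,4,5-trihydroxyphenyl)chroman-4-one, via A-ring quinone methide 8 (not isolated)
Conditions: 0.1 M aq HCl, rt, N2, 24–48 h; Sephadex LH-20 (EtOH), then RP-HPLC
Reagents that add atoms: none
Why: Acid-catalysed flavan-3,4-diol condensation (biomimetic Friedel–Crafts alkylation), in which 7 loses its C4 hydroxyl as water to give the A-ring para-quinone methide 8 (reacting as its O-protonated form, the 7-hydroxy-stabilised C4 cation), whose C4 is attacked by C8 of 6 (the enol-like carbon ortho to 7-OH, favoured by C7=C8 bond fixation in the chromanone) from the face anti to the 3-OH, setting C4 as 3,4-trans (4S); the 4β epimer and any 6-linked isomer are removed chromatographically.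

**Compound list**
1 | 4'-(benzyloxy)-2'-hydroxyacetophenone | CC(=O)c1ccc(OCc2ccccc2)cc1O | starting material
2 | 3,4,5-tris(benzyloxy)benzaldehyde | O=Cc1cc(OCc2ccccc2)c(OCc2ccccc2)c(OCc2ccccc2)c1 | starting material
3 | (E)-1-[4-(benzyloxy)-2-hydroxyphenyl]-3-[3,4,5-tris(benzyloxy)phenyl]prop-2-en-1-one | O=C(/C=C/c1cc(OCc2ccccc2)c(OCc2ccccc2)c(OCc2ccccc2)c1)c1ccc(OCc2ccccc2)cc1O | intermediate
4 | [4-(benzyloxy)-2-hydroxyphenyl][(2R,3S)-3-[3,4,5-tris(benzyloxy)phenyl]oxiran-2-yl]methanone, the (αR,βS)-chalcone epoxide | O=C(c1ccc(OCc2ccccc2)cc1O)[C@@H]1O[C@H]1c1cc(OCc2ccccc2)c(OCc2ccccc2)c(OCc2ccccc2)c1 | intermediate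
5 | (2R,3R)-7-(benzyloxy)-3-hydroxy-2-[3,4,5-tris(benzyloxy)phenyl]chroman-4-one | O=C1c2ccc(OCc3ccccc3)cc2O[C@H](c2cc(OCc3ccccc3)c(OCc3ccccc3)c(OCc3ccccc3)c2)[C@H]1O | intermediate
6 | (2R,3R)-3,7-dihydroxy-2-(3,4,5-trihydroxyphenyl)chroman-4-one, (+)-dihydrorobinetin | O=C1c2ccc(O)cc2O[C@H](c2cc(O)c(O)c(O)c2)[C@H]1O | intermediate
7 | (2R,3S,4R)-2-(3,4,5-trihydroxyphenyl)chromane-3,4,7-triol, (+)-leucorobinetinidin | O[C@@H]1c2ccc(O)cc2O[C@H](c2cc(O)c(O)c(O)c2)[C@H]1O | intermediate
8 | (2R,3S)-3-hydroxy-2-(3,4,5-trihydroxyphenyl)-2,3-dihydro-7H-chromen-7-one, the A-ring para-quinone methide | O=C1C=CC2=C[C@H](O)[C@@H](c3cc(O)c(O)c(O)c3)OC2=C1 | intermediate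
9 | (2R,3R)-3,7-dihydroxy-8-[(2R,3S,4S)-3,7-dihydroxy-2-(3,4,5-trihydroxyphenyl)chroman-4-yl]-2-(3,4,5-trihydroxyphenyl)chroman-4-one, robinetinidol-(4α→8)-dihydrorobinetin | O=C1c2ccc(O)c([C@@H]3c4ccc(O)cc4O[C@H](c4cc(O)c(O)c(O)c4)[C@H]3O)c2O[C@H](c2cc(O)c(O)c(O)c2)[C@H]1O | target

**Totals and risks**
Total steps: 5. Longest linear sequence: 5 (1 → 3 → 5 → 6 → 7 → 9).

The three steps most likely to fail:

Step 2, the proposed oxidative cyclisation. It may give low ee (BINOLate displaced by the phenolic substrate), or divert to the flavanone by oxa-Michael closure, to the aurone-type 5-exo product, or onward to the flavonol. The fallback uses known chemistry and runs from 3 back to 5. The phenol of 3 is capped (MOMCl, NaH, DMF) to give the 2'-O-methoxymethyl chalcone F1. This is a normal substrate for Juliá–Colonna epoxidation (poly-L-leucine, urea–H2O2, DBU, THF), which gives the (αR,βS)-epoxide F2. HCl in MeOH at 50 °C then removes the MOM group, and the freed phenol opens the benzylic epoxide carbon to give 5.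

Step 5, the interflavanyl coupling. The A-ring of 6 is a weak nucleophile, so self-condensation of 7, attack at C6 or on the pyrogallol B-ring, and the 4β epimer can all erode the yield; a modest yield is expected even when it works. The fallback runs from 7 to 9 and builds the lower heterocycle after the C–C bond. 7 is condensed with a tenfold excess of cheap 2,4-dihydroxyacetophenone (0.1 M HCl, dioxane–water) to give the 3-(flavan-4-yl)acetophenone F3; the 3- and 5-linked isomers are separable at this stage. BnBr/K2CO3/DMF etherifies the five free phenols but not the ketone-chelated one, giving the pentabenzyl ether F4. Claisen–Schmidt condensation with 2 gives the dimeric chalcone F5. Algar–Flynn–Oyamada closure (NaOH, H2O2, 0 °C, stopped at the dihydroflavonol, the two lower-unit diastereomers separated; or the step 2 catalyst once proven) gives the octabenzyl dimer F6. Hydrogenolysis (H2, Pd/C) then gives 9.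

Step 4, the free-phenolic diol. 7 is acid-labile and air-sensitive, may self-condense on neutralisation, and can be held up as borate complexes. The fallback runs from 5 to 9 and reduces before deprotecting. NaBH4 on 5 gives the stable, chromatographable tetrabenzyl diol F7. BF3·OEt2 (THF–CH2Cl2, −20 °C) with 6 (4 equiv) gives the upper-unit-protected dimer F8, and hydrogenolysis (H2, Pd/C) gives 9.

**Further compounds**
F1 | step 2 | (E)-1-[4-(benzyloxy)-2-(methoxymethoxy)phenyl]-3-[3,4,5-tris(benzyloxy)phenyl]prop-2-en-1-one | O=C(/C=C/c1cc(OCc2ccccc2)c(OCc2ccccc2)c(OCc2ccccc2)c1)c1ccc(OCc2ccccc2)cc1OCOC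
F2 | step 2 | [4-(benzyloxy)-2-(methoxymethoxy)phenyl][(2R,3S)-3-[3,4,5-tris(benzyloxy)phenyl]oxiran-2-yl]methanone | O=C(c1ccc(OCc2ccccc2)cc1OCOC)[C@@H]1O[C@H]1c1cc(OCc2ccccc2)c(OCc2ccccc2)c(OCc2ccccc2)c1
F3 | step 5 | 1-[3-[(2R,3S,4S)-3,7-dihydroxy-2-(3,4,5-trihydroxyphenyl)chroman-4-yl]-2,4-dihydroxyphenyl]ethan-1-one | CC(=O)c1ccc(O)c([C@@H]2c3ccc(O)cc3O[C@H](c3cc(O)c(O)c(O)c3)[C@H]2O)c1O
F4 | step 5 | 1-[4-(benzyloxy)-3-[(2R,3S,4S)-7-(benzyloxy)-3-hydroxy-2-[3,4,5-tris(benzyloxy)phenyl]chroman-4-yl]-2-hydroxyphenyl]ethan-1-one | CC(=O)c1ccc(OCc2ccccc2)c([C@@H]2c3ccc(OCc4ccccc4)cc3O[C@H](c3cc(OCc4ccccc4)c(OCc4ccccc4)c(OCc4ccccc4)c3)[C@H]2O)c1O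
F5 | step 5 | (E)-1-[4-(benzyloxy)-3-[(2R,3S,4S)-7-(benzyloxy)-3-hydroxy-2-[3,4,5-tris(benzyloxy)phenyl]chroman-4-yl]-2-hydroxyphenyl]-3-[3,4,5-tris(benzyloxy)phenyl]prop-2-en-1-one | O=C(/C=C/c1cc(OCc2ccccc2)c(OCc2ccccc2)c(OCc2ccccc2)c1)c1ccc(OCc2ccccc2)c([C@@H]2c3ccc(OCc4ccccc4)cc3O[C@H](c3cc(OCc4ccccc4)c(OCc4ccccc4)c(OCc4ccccc4)c3)[C@H]2O)c1O
F6 | step 5 | (2R,3R)-7-(benzyloxy)-8-[(2R,3S,4S)-7-(benzyloxy)-3-hydroxy-2-[3,4,5-tris(benzyloxy)phenyl]chroman-4-yl]-3-hydroxy-2-[3,4,5-tris(benzyloxy)phenyl]chroman-4-one | O=C1c2ccc(OCc3ccccc3)c([C@@H]3c4ccc(OCc5ccccc5)cc4O[C@H](c4cc(OCc5ccccc5)c(OCc5ccccc5)c(OCc5ccccc5)c4)[C@H]3O)c2O[C@H](c2cc(OCc3ccccc3)c(OCc3ccccc3)c(OCc3ccccc3)c2)[C@H]1O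
F7 | step 4 | (2R,3S,4R)-7-(benzyloxy)-2-[3,4,5-tris(benzyloxy)phenyl]chromane-3,4-diol | O[C@@H]1c2ccc(OCc3ccccc3)cc2O[C@H](c2cc(OCc3ccccc3)c(OCc3ccccc3)c(OCc3ccccc3)c2)[C@H]1O
F8 | step 4 | (2R,3R)-8-[(2R,3S,4S)-7-(benzyloxy)-3-hydroxy-2-[3,4,5-tris(benzyloxy)phenyl]chroman-4-yl]-3,7-dihydroxy-2-(3,4,5-trihydroxyphenyl)chroman-4-one | O=C1c2ccc(O)c([C@@H]3c4ccc(OCc5ccccc5)cc4O[C@H](c4cc(OCc5ccccc5)c(OCc5ccccc5)c(OCc5ccccc5)c4)[C@H]3O)c2O[C@H](c2cc(O)c(O)c(O)c2)[C@H]1O
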